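- The gamma run had received 25.0% of its charge of starting material at 1.50 h; of the charge, 13.1% stood free and 2.1% as target, which leaves 4.67 parts out of view per part of target. This number of parts, the loss ratio, is a selectivity factor read early in the run, and the scatter of the target reading alone gives it about 14.3% uncertainty.
- Catalyst: the flask has twice the [catalyst] of the gamma run. I took the loss as first order in [starting material] and the target step as first order in [catalyst] and, at fixed [catalyst], pseudo-first-order in [starting material], so log10 of the ratio falls by 0.301, from 0.669 to 0.368, which is a ratio of 2.33. On that reckoning 30.0% of the charge goes through the catalyst, and this scaling is my guess.
- Starting material: the free level in the gamma run read 20.1% at 6.00 h; taken as a steady state under the feed, that gives a removal constant of 0.829 h⁻¹ and a half-life of 0.836 h in the gamma run. The 54.0 h after the end of the feed in the flask are 64.6 such half-lives, or 19.4 powers of ten, so I expected none left.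
- Protic impurity: in the flask it amounts to 2.00% of the charge, far less than the share through the catalyst.
- Time: at 6.00 h the gamma ratio had reached 8.40, more than early on, so I expected target to leak away and to fall once the feed ended.

in all of them: catalyst 2 mol%

| flask | starting material | protic impurity | remark | time |
|---|---|---|---|---|
| gamma | 12 mM (fed, over 6.0 h) | 0.48 mM | run made earlier |  |
| flask | 24 mM (fed, over 6.0 h) | 0.480 mM |  | 2.5 d |

- gamma (time / h: target / %, starting material / %): 0.500: 0.6, 6.5; 1.50: 2.1, 13.1; 3.00: 4.1, 17.3; 4.00: 5.7, 19.4; 6.00: 8.5, 20.1

(standard deviation of a reading: 0.3 percentage points)

- a reading or a percentage of target counts all its forms, free or not
- the reaction counts as stopped when no species that holds the starting material changes by six tenths of a point or more over the second half of the time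
- percentages count the whole charge, also what has not yet gone in
- no earlier run changes the charge of catalyst; that part of a forecast is a guess
- a reading of starting material is of its free form alone

* at 2.5 d, what has stopped the reaction, if anything has (forward and back rates have come level / it is still moving / no working catalyst is left / all of the starting material has reacted)
* the target standing at 2.5 d, as a percentage of the starting material charged
* amount of target if the flask were left three thousand times as long, in percent of the starting material charged

- The forecast said it is still moving, with 80% of target and 97% in the long run, on the ground that “The pool should eventually drain nearly completely”. My reckoning differs from it: 30.0% of the charge through the catalyst, and no starting material left at 2.5 d.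
- The flask gave: all of the starting material has reacted, with 7.75% of target at 2.5 d and 7.75% in the long run.

    target ⇌ isomer of the product (K = 3.10, k = 9.50 × 10⁻⁵ s⁻¹)
    starting material + target ⇌ idle adduct, settled at all times (K = 69.0 M⁻¹)
    starting material → side product (k = 1.80 × 10⁻⁴ s⁻¹)
    starting material + protic impurity → quenched substrate (k = 0.220 M⁻¹ s⁻¹)
    starting material + catalyst → catalyst + target (k = 0.180 M⁻¹ s⁻¹)

- At 0.174 d the flask used starting material 2.1 times as fast for side product as through the catalyst, against the loss ratio of 2.33 I had scaled from the gamma readings, and up to 2.5 d the catalyst step turned over 31.8% of the charge, against my 30.0%. At 2.50 d the flask held 7.75% of this as target and 24.0% as isomer of the product. The neighbour with 8 mol% of catalyst scales to a ratio of 0.583, a share of 63.2%; there, target and isomer of the product held 64.4% at 2.50 d, of which 15.7% was target.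

All runs were generated by integration with constants of no real substance; the scatter is artificial.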